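# Proposed total synthesis of CNP0170350.1

## Analysis of the target

Locants in the prose follow the target: C1 is the ring CH bearing the exocyclic methylene C7 (C7–O–aryl), C2 the methyl-bearing alkene carbon, C3 the alkene CH, C4 the ring CH2, C5 the CH–OAc and C6 the C(CH3)2 carbon. Systematic names in the steps carry their own locants.

- The target is a monocyclic α-cyclogeranyl-type terpenoid: one cyclohexene ring (C1–C6) with a trisubstituted C2=C3 double bond, a quaternary gem-dimethyl carbon C6, a secondary acetate at C5 and a C7 methylene ether to O7 of umbelliferone.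
- There are two stereocentres, C1 and C5, both R. They flank the quaternary C6, and C7 and the acetoxy group are trans (1,3-anti across C6).
- Chair cyclisation of an E-configured epoxy-diene gives the cis arrangement, so the trans relationship has to be set deliberately.
- The coumarin is a base-labile lactone, a conjugate acceptor and a photoreactive chromophore, so it can only enter after all organometallic steps.
- The Δ2 double bond must not drift to the tetrasubstituted C1=C2 or the exocyclic position, and the C5 carbinol is neopentyl-type, so inversion by SN2 is not available.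
- The hard points are: the C1–C7 bond at a carbon wedged between C6 and C2; the 1,3-trans relation across a quaternary carbon; the alkene regiochemistry; and the absolute configuration at C5.
- The feature the route exploits: C6, its two flanking stereocentres C1 and C5, and C3 para to C6 form the pattern of a 4,4-dimethylcyclohexa-2,5-dienone. C3 is the carbonyl carbon, C2 (with its methyl) and C4 are the α-carbons, and C1 and C5 are the two β-carbons of one flat, achiral dienone.

## Retrosynthetic reasoning

**C5 O–acyl and O–silyl bonds (15 to 14 to 13).** The acetate is put on last because no earlier step tolerates an ester next to an enolisable or organometallic centre. Alcohol 14 comes from silyl ether 13. Both steps take place at oxygen and leave C5 untouched.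

**C7–O(aryl) bond (13 to 11 + 12).** The ether is cut at C7–O, not at the aryl–O bond, because umbelliferone 12 is an acidic phenol suited to a Mitsunobu reaction with primary alcohol 11. This places the coumarin after every organometallic and hydride step. The forward reaction is an SN2 at a β-branched primary carbon; no stereocentre is involved.

**C7–Si and C3–OTf adjustments (11 to 10 to 9).** The C7 hydroxyl is masked as an alkoxysilyl group that survives carbanion chemistry and is revealed by oxidation. The C3–H bond comes from hydride replacement of an enol triflate. Both are functional-group steps that do not touch C1, C5 or the position of the double bond.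

**Key disconnection: C1–C7 bond plus the C3–O sulfonyl bond (9 to 7).** Cutting C1–C7 turns the ring into enone 7, in which C1 is the β-carbon, C2 the α-carbon and C3 the carbonyl carbon. Forward, a conjugate addition of a hydroxymethyl anion equivalent forms the most hindered C–C bond and sets C1 anti to the C5 silyloxy group. It also produces the enolate exactly across C2–C3; trapping it as the triflate fixes the Δ2 position. A cut at C1–C6 (cationic cyclisation) leaves all three issues to the intrinsic bias of a carbocation.

**C5–O bond (7 to 6 to 4).** In dienone 4 the carbon C5 is the β-carbon of the unsubstituted enone arm. A catalytic enantioselective β-borylation with oxidation installs the C5 oxygen there; the 2-methyl group steers boron away from the other arm. The forward reaction has to distinguish the two faces of one enone arm of a flat molecule. This is the only reagent-controlled stereochemical step; C1 is then relayed from C5.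

**C4–C5 unsaturation and ring construction (4 to 3 to 1 + 2).** Dienone 4 comes from enone 3 by dehydrogenation; the quaternary carbon blocks aromatisation. Enone 3 is the annulation product of aldehyde 1 and vinyl ketone 2. The aldehyde α-carbon becomes C6 and the ethyl group of 2 supplies C2 with its methyl group.

## Alternatives that were turned down

**Alternative 1: biomimetic epoxy-olefin cyclisation (the textbook route; C1–C6 bond).**
- Forward: 12 is O-nerylated and the terminal alkene is epoxidised asymmetrically to the (Z)-epoxide A1. A Lewis acid such as ZrCl4 or SnCl4 then closes the ring and would give 14 directly.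
- Turned down: only the Z geometry can give the trans product, through a chair with C7 axial, and leakage through boat geometries mixes cis and trans.
- The tertiary C2 cation can lose a proton in three directions (Δ2, tetrasubstituted Δ1, exocyclic), and it can also be captured by the C5 oxygen.
- The electron-rich coumarin and its Lewis-basic lactone sit in the substrate during the cationic step.
- The route is short but leaves every selectivity of the target to an unbiased carbocation.

**Alternative 2: decarboxylative radical fragment union at C1–C7.**
- Forward: the aryloxymethyl radical from acid A2 is generated anodically or with a photocatalyst such as Ir[dF(CF3)ppy]2(dtbbpy)PF6 and adds to enone 7 (Giese reaction), giving ketone A3 with the coumarin already attached.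
- Turned down: the radical–polar crossover ends in protonation, so A3 is a ketone with two enolisable α-carbons.
- The Δ2 alkene would need enolisation toward the hindered, methyl-bearing C2, whereas kinetic deprotonation at C4 would expel the C5 silyloxy group.
- The coumarin is a triplet-energy acceptor and a radical acceptor at its own 3,4-double bond.
- The ionic addition chosen forms the same bond and keeps the enolate.

**Alternative 3: skeletal change from a pinane (oxygen insertion into the one-carbon bridge).**
- The target is formally a pin-2-ene whose CH2 bridge has been cut at C5. Forward: Baeyer–Villiger oxidation of the cyclobutanone chrysanthenone A4 to the bridged lactone A5, then hydride reduction to diol A6.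
- Turned down: the lactone bridge necessarily holds C7 and the C5 oxygen cis, which is the C5 epimer of what is needed.
- Correction would need an SN2 inversion at a neopentyl secondary carbon, or an oxidation–reduction pair without control.
- Migratory aptitude favours the allylic bridgehead C1, which puts the oxygen on the wrong carbon, and the peracid competes for the alkene.

Key step: step 5

Remark: the SMILES is read as the (1R,5R) isomer with the C5 acetoxy and C1 aryloxymethyl groups trans. The sense of induction of the chiral copper catalyst in step 3 is not predicted here; the ligand enantiomer is defined as the one that gives (5R)-6.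

## Route

Step 1
Reactants: 1 isobutyraldehyde (2-methylpropanal); 2 ethyl vinyl ketone (pent-1-en-3-one)
Product: 3 2,4,4-trimethylcyclohex-2-en-1-one
Conditions: H2SO4 (cat.), toluene, 45 °C then reflux (Dean–Stark)
Reagents that add atoms: none
Why: Acid-catalysed Robinson-type annulation: Michael addition of the aldehyde enol to the vinyl ketone, then aldol condensation of the ethyl-side α-carbon onto the aldehyde; the fully substituted aldehyde α-carbon becomes the quaternary carbon and the ethyl group supplies the 2-methyl group.

Step 2
Reactants: 3 2,4,4-trimethylcyclohex-2-en-1-one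
Product: 4 2,4,4-trimethylcyclohexa-2,5-dien-1-one
Conditions: IBX (2 equiv), DMSO/fluorobenzene, 75 °C
Reagents that add atoms: none
Why: α′,β′-Dehydrogenation of an enone with 2-iodoxybenzoic acid; the quaternary carbon blocks aromatisation and γ-oxidation, so the cross-conjugated dienone is the only unsaturation pattern available.

Step 3
Reactants: 4 2,4,4-trimethylcyclohexa-2,5-dien-1-one
Product: 6 (5R)-5-hydroxy-2,4,4-trimethylcyclohex-2-en-1-one, via pinacol boronate 5 (not isolated)
Conditions: CuCl (5 mol%), NaOt-Bu (10 mol%), Taniaphos SL-T001 ligand (6 mol%, enantiomer giving 5R), B2pin2 (1.05 equiv), MeOH (2 equiv), THF, 0 °C to rt; then NaBO3·4H2O, THF/H2O, rt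
Reagents that add atoms: bis(pinacolato)diboron, CC1(C)OB(OC1(C)C)B1OC(C)(C)C(C)(C)O1 (boron of 5); sodium perborate, [Na+].[O-]OB=O (oxygen of the hydroxyl group)
Why: Copper-catalysed enantioselective β-borylation of a cyclic enone (a ligated Cu–Bpin species adds 1,4 and methanol releases the product), then stereoretentive C–B oxidation; the 2-methyl group deactivates and shields its own arm so boron goes to the unsubstituted β-carbon, and the chiral bisphosphine selects the enone face, which sets C5 as R.

Step 4
Reactants: 6 (5R)-5-hydroxy-2,4,4-trimethylcyclohex-2-en-1-one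
Product: 7 (5R)-5-[(tert-butyldimethylsilyl)oxy]-2,4,4-trimethylcyclohex-2-en-1-one
Conditions: TBSOTf, 2,6-lutidine, CH2Cl2, −78 to 0 °C
Reagents that add atoms: tert-butyldimethylsilyl trifluoromethanesulfonate, CC(C)(C)[Si](C)(C)OS(=O)(=O)C(F)(F)F
Why: Silylation of a hindered secondary alcohol with a silyl triflate at low temperature, where O-silylation outruns enolisation; the silyl ether blocks retro-aldol and elimination pathways of the β-oxygenated ketone and supplies the bulky group that directs step 5.

Step 5
Reactants: 7 (5R)-5-[(tert-butyldimethylsilyl)oxy]-2,4,4-trimethylcyclohex-2-en-1-one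
Product: 9 (3S,5R)-5-[(tert-butyldimethylsilyl)oxy]-3-{[dimethyl(propan-2-yloxy)silyl]methyl}-2,4,4-trimethylcyclohex-1-en-1-yl trifluoromethanesulfonate, via magnesium enolate 8 (not isolated)
Conditions: (i-PrO)Me2SiCH2MgCl (2 equiv; from (i-PrO)Me2SiCH2Cl, Mg, THF), CuI (15 mol%), THF, −78 to −30 °C; then N-(5-chloropyridin-2-yl)triflimide, DMPU, −78 °C to rt
Reagents that add atoms: (chloromethyl)dimethyl(propan-2-yloxy)silane, CC(C)O[Si](C)(C)CCl; magnesium, [Mg] (metal of 8); N-(5-chloropyridin-2-yl)-1,1,1-trifluoro-N-(trifluoromethylsulfonyl)methanesulfonamide, O=S(=O)(N(c1ccc(Cl)cn1)S(=O)(=O)C(F)(F)F)C(F)(F)F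
Why: The closest known reaction type is the copper-catalysed conjugate addition of a Grignard reagent with in-situ O-sulfonylation of the enolate, run here with the silylmethyl Grignard reagent that serves as a hydroxymethyl anion equivalent. Transmetalation gives a silylmethyl species of monovalent copper that forms a π-complex with the enone, adds to the β-carbon (C1 in target numbering) and collapses by reductive elimination to magnesium enolate 8, whose double bond lies specifically across C2–C3. No ring is closed; the step forms the C1–C7 bond at the carbon wedged between the quaternary C6 and the methyl-bearing C2. The new stereocentre C1 is controlled by the C5 silyloxy group: the stereoelectronically preferred axial attack on the half-chair with OTBS pseudo-equatorial comes from the face opposite that group, whereas syn attack would need either a 1,3-diaxial encounter with OTBS or a twist-boat transition state, so C7 should end up trans to the C5 oxygen. The selectivities needed are 1,4 over 1,2 addition (secured by copper), anti over syn attack (secured by the C5 substituent) and regiochemical integrity of the enolate (secured by trapping at low temperature before it can equilibrate toward C4 and expel silanolate). Sulfonylation at oxygen by the pyridyl triflimide freezes the enolate as enol triflate 9, which fixes the future Δ2 double bond and leaves C3 ready for replacement of OTf by hydrogen.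

Step 6
Reactants: 9 (3S,5R)-5-[(tert-butyldimethylsilyl)oxy]-3-{[dimethyl(propan-2-yloxy)silyl]methyl}-2,4,4-trimethylcyclohex-1-en-1-yl trifluoromethanesulfonate
Product: 10 tert-butyl{[(1R,5R)-5-{[dimethyl(propan-2-yloxy)silyl]methyl}-4,6,6-trimethylcyclohex-3-en-1-yl]oxy}dimethylsilane
Conditions: Pd(PPh3)4 (5 mol%), LiCl (3 equiv), Bu3SnH (1.5 equiv), THF, 65 °C
Reagents that add atoms: none
Why: Palladium-catalysed hydride reduction of an enol triflate (oxidative addition to zerovalent palladium, tin-to-palladium hydride transfer, reductive elimination) replaces OTf by H without moving the double bond; the neutral conditions leave both silyl groups and both stereocentres untouched.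

Step 7
Reactants: 10 tert-butyl{[(1R,5R)-5-{[dimethyl(propan-2-yloxy)silyl]methyl}-4,6,6-trimethylcyclohex-3-en-1-yl]oxy}dimethylsilane
Product: 11 {(1R,5R)-5-[(tert-butyldimethylsilyl)oxy]-2,6,6-trimethylcyclohex-2-en-1-yl}methanol
Conditions: KF, KHCO3, 30% H2O2, THF/MeOH, rt to 45 °C
Reagents that add atoms: hydrogen peroxide, OO
Why: Tamao oxidation: the fluoride-activated alkoxysilane takes up hydroperoxide and the C7 methylene migrates from silicon to oxygen; the trisubstituted alkene is inert to buffered H2O2 and the hindered secondary silyl ether survives KF in methanol.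

Step 8
Reactants: 11 {(1R,5R)-5-[(tert-butyldimethylsilyl)oxy]-2,6,6-trimethylcyclohex-2-en-1-yl}methanol; 12 umbelliferone (7-hydroxy-2H-chromen-2-one)
Product: 13 7-({(1R,5R)-5-[(tert-butyldimethylsilyl)oxy]-2,6,6-trimethylcyclohex-2-en-1-yl}methoxy)-2H-chromen-2-one
Conditions: PPh3, DIAD, THF, 0 to 45 °C
Reagents that add atoms: none
Why: Mitsunobu etherification: the primary alcohol is activated as its alkoxyphosphonium ion and displaced at C7 by the acidic 7-hydroxycoumarin; no stereocentre is involved and the coumarin enters only after all organometallic steps.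

Step 9
Reactants: 13 7-({(1R,5R)-5-[(tert-butyldimethylsilyl)oxy]-2,6,6-trimethylcyclohex-2-en-1-yl}methoxy)-2H-chromen-2-one
Product: 14 7-{[(1R,5R)-5-hydroxy-2,6,6-trimethylcyclohex-2-en-1-yl]methoxy}-2H-chromen-2-one
Conditions: HF·pyridine, pyridine, THF, 0 °C to rt
Reagents that add atoms: none
Why: Fluoride-driven cleavage of the silyl ether under buffered conditions that leave the lactone, the aryl ether and the alkene alone; only the Si–O bond breaks, so C5 keeps its configuration.

Step 10
Reactants: 14 7-{[(1R,5R)-5-hydroxy-2,6,6-trimethylcyclohex-2-en-1-yl]methoxy}-2H-chromen-2-one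
Product: 15 (1R,5R)-4,6,6-trimethyl-5-{[(2-oxo-2H-chromen-7-yl)oxy]methyl}cyclohex-3-en-1-yl acetate (target)
Conditions: Ac2O, pyridine, DMAP (cat.), CH2Cl2, rt
Reagents that add atoms: acetic anhydride, CC(=O)OC(C)=O
Why: DMAP-catalysed acylation of the hindered secondary alcohol at oxygen, with retention at C5.

## Compound list

1 | isobutyraldehyde (2-methylpropanal) | CC(C)C=O | starting material
2 | ethyl vinyl ketone (pent-1-en-3-one) | CCC(=O)C=C | starting material
3 | 2,4,4-trimethylcyclohex-2-en-1-one | CC1=CC(C)(C)CCC1=O | intermediate
4 | 2,4,4-trimethylcyclohexa-2,5-dien-1-one | CC1=CC(C)(C)C=CC1=O | intermediate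
5 | (5R)-2,4,4-trimethyl-5-(4,4,5,5-tetramethyl-1,3,2-dioxaborolan-2-yl)cyclohex-2-en-1-one (formed in the flask in step 3) | CC1(C)OB(OC1(C)C)[C@@H]2CC(=O)C(C)=CC2(C)C | intermediate
6 | (5R)-5-hydroxy-2,4,4-trimethylcyclohex-2-en-1-one | O[C@@H]1CC(=O)C(C)=CC1(C)C | intermediate
7 | (5R)-5-[(tert-butyldimethylsilyl)oxy]-2,4,4-trimethylcyclohex-2-en-1-one | CC(C)(C)[Si](C)(C)O[C@@H]1CC(=O)C(C)=CC1(C)C | intermediate
8 | chloromagnesium (3S,5R)-5-[(tert-butyldimethylsilyl)oxy]-3-{[dimethyl(propan-2-yloxy)silyl]methyl}-2,4,4-trimethylcyclohex-1-en-1-olate (formed in the flask in step 5) | CC(C)(C)[Si](C)(C)O[C@@H]1CC(O[Mg]Cl)=C(C)[C@@H](C[Si](C)(C)OC(C)C)C1(C)C | intermediate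
9 | (3S,5R)-5-[(tert-butyldimethylsilyl)oxy]-3-{[dimethyl(propan-2-yloxy)silyl]methyl}-2,4,4-trimethylcyclohex-1-en-1-yl trifluoromethanesulfonate | CC(C)(C)[Si](C)(C)O[C@@H]1CC(OS(=O)(=O)C(F)(F)F)=C(C)[C@@H](C[Si](C)(C)OC(C)C)C1(C)C | intermediate
10 | tert-butyl{[(1R,5R)-5-{[dimethyl(propan-2-yloxy)silyl]methyl}-4,6,6-trimethylcyclohex-3-en-1-yl]oxy}dimethylsilane | CC(C)(C)[Si](C)(C)O[C@@H]1CC=C(C)[C@@H](C[Si](C)(C)OC(C)C)C1(C)C | intermediate
11 | {(1R,5R)-5-[(tert-butyldimethylsilyl)oxy]-2,6,6-trimethylcyclohex-2-en-1-yl}methanol | CC(C)(C)[Si](C)(C)O[C@@H]1CC=C(C)[C@@H](CO)C1(C)C | intermediate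
12 | umbelliferone (7-hydroxy-2H-chromen-2-one) | Oc1ccc2ccc(=O)oc2c1 | starting material
13 | 7-({(1R,5R)-5-[(tert-butyldimethylsilyl)oxy]-2,6,6-trimethylcyclohex-2-en-1-yl}methoxy)-2H-chromen-2-one | CC(C)(C)[Si](C)(C)O[C@@H]1CC=C(C)[C@@H](COc2ccc3ccc(=O)oc3c2)C1(C)C | intermediate
14 | 7-{[(1R,5R)-5-hydroxy-2,6,6-trimethylcyclohex-2-en-1-yl]methoxy}-2H-chromen-2-one | O[C@@H]1CC=C(C)[C@@H](COc2ccc3ccc(=O)oc3c2)C1(C)C | intermediate
15 | (1R,5R)-4,6,6-trimethyl-5-{[(2-oxo-2H-chromen-7-yl)oxy]methyl}cyclohex-3-en-1-yl acetate | CC(=O)O[C@@H]1CC=C(C)[C@@H](COc2ccc3ccc(=O)oc3c2)C1(C)C | target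

## Step count and risk assessment

Total step count: 10. Longest linear sequence: 10 steps (1 and 2 to 15); 12 is bought and enters in step 8.

**Step 5 (key step).**
- Most likely to go wrong: slow transfer of the bulky silylmethyl group from copper to the shielded β-carbon. Then 1,2-addition to the carbonyl, or α′-deprotonation followed by loss of the silyloxy group, can take over.
- Less likely: incomplete facial selectivity, or sluggish O-sulfonylation of the hindered magnesium enolate.
- Fallback, from 7 back to 11, using a [2,3]-sigmatropic rearrangement instead of an intermolecular addition: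
  - Luche reduction of 7 (NaBH4, CeCl3·7H2O, MeOH, −78 °C) should give mainly the cis allylic alcohol (1S,5R)-5-[(tert-butyldimethylsilyl)oxy]-2,4,4-trimethylcyclohex-2-en-1-ol F1.
  - Mitsunobu inversion with 4-nitrobenzoic acid (PPh3, DIAD) gives (1R,5R)-5-[(tert-butyldimethylsilyl)oxy]-2,4,4-trimethylcyclohex-2-en-1-yl 4-nitrobenzoate F2.
  - Methanolysis (K2CO3, MeOH) gives the trans alcohol (1R,5R)-5-[(tert-butyldimethylsilyl)oxy]-2,4,4-trimethylcyclohex-2-en-1-ol F3. Should the reduction give F3 directly, the inversion is skipped.
  - Alkylation with Bu3SnCH2I (KH, THF) gives tributyl[({(1R,5R)-5-[(tert-butyldimethylsilyl)oxy]-2,4,4-trimethylcyclohex-2-en-1-yl}oxy)methyl]stannane F4.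
  - Tin–lithium exchange (n-BuLi, THF, −78 °C) triggers the Still–Wittig rearrangement. It is suprafacial, so C7 is delivered to C1 on the face of the departing oxygen, trans to the C5 silyloxy group, and the double bond moves to C2=C3. This gives 11 directly.

**Step 3.**
- Most likely to go wrong: insufficient discrimination between the two faces of the nearly flat dienone, or further borylation of the methyl-bearing enone arm.
- Fallback, from 4 back to 6:
  - Iminium-catalysed asymmetric nucleophilic epoxidation of the unsubstituted enone arm (9-amino-9-deoxy-epi-quinine trifluoroacetate or its quinidine-derived counterpart, aqueous H2O2, dioxane) gives (1S,6S)-3,5,5-trimethyl-7-oxabicyclo[4.1.0]hept-3-en-2-one F5.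
  - Reductive cleavage of the Cα–O bond with the selenolate from PhSeSePh and NaBH4 (EtOH, AcOH) keeps the Cβ–O bond and gives 6.

**Step 8.**
- Most likely to go wrong: slow displacement at the β-branched C7 next to the quaternary C6, so that the alkoxyphosphonium ion is consumed by alkylation of the reduced azodicarboxylate.
- Fallback, from 11 back to 13, with reversed polarity: 11 acts as the nucleophile in a palladium-catalysed C–O coupling with commercial 7-bromo-2H-chromen-2-one ([Pd(C3H5)Cl]2, a bulky di-tert-butyl biaryl phosphine, Cs2CO3, toluene, 80 °C). No substitution takes place at C7, so its hindrance no longer matters. No new compound is made (F0).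

**Step 6.**
- Most likely to go wrong: sluggish oxidative addition of zerovalent palladium into the tetrasubstituted enol triflate, with competing S–O cleavage back to the ketone.
- Fallback, from 7 through enolate 8 back to 10:
  - The enolate from the conjugate addition is quenched with ClP(O)(OEt)2 to give (3S,5R)-5-[(tert-butyldimethylsilyl)oxy]-3-{[dimethyl(propan-2-yloxy)silyl]methyl}-2,4,4-trimethylcyclohex-1-en-1-yl diethyl phosphate F6.
  - Dissolving-metal reduction (Li, EtNH2, t-BuOH, THF, −78 °C) cleaves the vinylic C–O bond and gives 10.

## Further compounds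

F1 | step 5 | (1S,5R)-5-[(tert-butyldimethylsilyl)oxy]-2,4,4-trimethylcyclohex-2-en-1-ol | CC(C)(C)[Si](C)(C)O[C@@H]1C[C@H](O)C(C)=CC1(C)C
F2 | step 5 | (1R,5R)-5-[(tert-butyldimethylsilyl)oxy]-2,4,4-trimethylcyclohex-2-en-1-yl 4-nitrobenzoate | CC(C)(C)[Si](C)(C)O[C@@H]1C[C@@H](OC(=O)c2ccc(cc2)[N+](=O)[O-])C(C)=CC1(C)C
F3 | step 5 | (1R,5R)-5-[(tert-butyldimethylsilyl)oxy]-2,4,4-trimethylcyclohex-2-en-1-ol | CC(C)(C)[Si](C)(C)O[C@@H]1C[C@@H](O)C(C)=CC1(C)C
F4 | step 5 | tributyl[({(1R,5R)-5-[(tert-butyldimethylsilyl)oxy]-2,4,4-trimethylcyclohex-2-en-1-yl}oxy)methyl]stannane | CC(C)(C)[Si](C)(C)O[C@@H]1C[C@@H](OC[Sn](CCCC)(CCCC)CCCC)C(C)=CC1(C)C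
F5 | step 3 | (1S,6S)-3,5,5-trimethyl-7-oxabicyclo[4.1.0]hept-3-en-2-one | O1[C@@H]2[C@H]1C(=O)C(C)=CC2(C)C
F0 | step 8 | none | none
F6 | step 6 | (3S,5R)-5-[(tert-butyldimethylsilyl)oxy]-3-{[dimethyl(propan-2-yloxy)silyl]methyl}-2,4,4-trimethylcyclohex-1-en-1-yl diethyl phosphate | CC(C)(C)[Si](C)(C)O[C@@H]1CC(OP(=O)(OCC)OCC)=C(C)[C@@H](C[Si](C)(C)OC(C)C)C1(C)C
A1 | alternative 1 | 7-({(2Z)-5-[(2R)-3,3-dimethyloxiran-2-yl]-3-methylpent-2-en-1-yl}oxy)-2H-chromen-2-one | C/C(CC[C@H]1OC1(C)C)=C/COc1ccc2ccc(=O)oc2c1
A2 | alternative 2 | [(2-oxo-2H-chromen-7-yl)oxy]acetic acid | OC(=O)COc1ccc2ccc(=O)oc2c1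
A3 | alternative 2 | 7-({(1R,5R)-5-[(tert-butyldimethylsilyl)oxy]-2,6,6-trimethyl-3-oxocyclohexyl}methoxy)-2H-chromen-2-one (mixture at C2) | CC(C)(C)[Si](C)(C)O[C@@H]1CC(=O)C(C)[C@@H](COc2ccc3ccc(=O)oc3c2)C1(C)C
A4 | alternative 3 | (1R,5S)-2,7,7-trimethylbicyclo[3.1.1]hept-2-en-6-one (chrysanthenone) | O=C1[C@H]2CC=C(C)[C@@H]1C2(C)C
A5 | alternative 3 | (1R,5S)-2,8,8-trimethyl-6-oxabicyclo[3.2.1]oct-2-en-7-one | O=C1O[C@H]2CC=C(C)[C@@H]1C2(C)C
A6 | alternative 3 | (1S,5R)-5-(hydroxymethyl)-4,6,6-trimethylcyclohex-3-en-1-ol | O[C@H]1CC=C(C)[C@@H](CO)C1(C)C
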